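**Strategy.** The cyclopentane (C1 quaternary, C2 bearing the 2‑methylprop‑1‑enyl group, C3H2, C4–Me, C5–CH2OAr) is traced back to a cyclohexane: the vinylic CH attached to C2 is a former ring carbon that sat between C1 and C2. A fully substituted cyclohexanone is α‑tosyloxylated at its only enolisable position; hydride reduction and an aluminium‑promoted semipinacol 1,2‑shift of C1 onto the tosylate carbon then form the C1–C2 bond, contract the ring, fix C2 by inversion and expel the carbinol carbon as a formyl group. Wittig olefination, Mitsunobu etherification with umbelliferone and ester cleavage complete the route.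

Key step: step 7

Remark: the C2 methyl centre of 7, 8 and 10 is epimerisable (drawn as the all‑equatorial 2S epimer; imine 14 is drawn without configuration there) and is fixed only in step 5. In 15–19 the cyclohexane is numbered from the quaternary carbon (C1; C2 = CH–CH2OSi, C3 = CH–Me, C5 = α‑carbon, C6 = C=O or CH–OH).

Step 1
Reactants: 1 propanal; 2 pent‑1‑en‑3‑one
Product: 3 (2S)‑2‑methyl‑5‑oxoheptanal
Conditions: (R)‑2‑[methoxy(diphenyl)methyl]pyrrolidine (5 mol %), ethyl 3,4‑dihydroxybenzoate (20 mol %), neat, 4 °C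
Reagents that add atoms: propanal, CCC=O; pent‑1‑en‑3‑one, C=CC(=O)CC
Why: Enamine‑catalysed asymmetric Michael addition of an aldehyde to a vinyl ketone, in which the diphenyl(methoxy)methyl group shields one enamine face so that the (R)‑catalyst should deliver the (S) α‑centre.

Step 2
Reactants: 3 (2S)‑2‑methyl‑5‑oxoheptanal
Product: 4 (4S)‑2,4‑dimethylcyclohex‑2‑en‑1‑one
Conditions: LiOH (0.2 equiv), i‑PrOH, rt
Reagents that add atoms: none
Why: Intramolecular aldol condensation (Robinson‑type closure) of the ketone α′‑CH2 onto the aldehyde, after which the stereocentre is C4 of the enone; mild base should limit its epimerisation.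

Step 3
Reactants: 4 (4S)‑2,4‑dimethylcyclohex‑2‑en‑1‑one; 5 (chloromethyl)dimethyl(propan‑2‑yloxy)silane; 6 hydrogen peroxide
Product: 8 (2S,3R,4S)‑3‑(hydroxymethyl)‑2,4‑dimethylcyclohexan‑1‑one, via (2S,3R,4S)‑3‑{[dimethyl(propan‑2‑yloxy)silyl]methyl}‑2,4‑dimethylcyclohexan‑1‑one 7 (not isolated)
Conditions: 5, Mg, THF; 4, CuI (10 mol %), THF, −30 → 0 °C; aq NH4Cl; then KF, KHCO3, 30 % H2O2, THF/MeOH, rt
Reagents that add atoms: (chloromethyl)dimethyl(propan‑2‑yloxy)silane, CC(C)O[Si](C)(C)CCl (as its Grignard reagent, delivers CH2); hydrogen peroxide, OO (delivers O)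
Why: Copper‑catalysed conjugate addition of the Tamao hydroxymethyl‑anion equivalent should occur anti to the C4 methyl group (trans‑3,4), and Tamao oxidation then converts the C–Si bond into C–OH.

Step 4
Reactants: 8 (2S,3R,4S)‑3‑(hydroxymethyl)‑2,4‑dimethylcyclohexan‑1‑one; 9 tert‑butyl(chloro)diphenylsilane
Product: 10 (2S,3R,4S)‑3‑({[tert‑butyl(diphenyl)silyl]oxy}methyl)‑2,4‑dimethylcyclohexan‑1‑one
Conditions: TBDPSCl, imidazole, DMF, rt
Reagents that add atoms: tert‑butyl(chloro)diphenylsilane, CC(C)(C)[Si](Cl)(c1ccccc1)c1ccccc1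
Why: Standard silylation of the primary alcohol gives an ether that should survive the later oxidising, Lewis‑acidic and basic steps.

Step 5
Reactants: 10 (2S,3R,4S)‑3‑({[tert‑butyl(diphenyl)silyl]oxy}methyl)‑2,4‑dimethylcyclohexan‑1‑one; 11 (S)‑1‑phenylethan‑1‑amine; 12 tert‑butyl prop‑2‑enoate; 13 water
Product: 16 tert‑butyl 3‑[(1S,2R,3S)‑2‑({[tert‑butyl(diphenyl)silyl]oxy}methyl)‑1,3‑dimethyl‑6‑oxocyclohexyl]propanoate, via (3R,4S)‑3‑({[tert‑butyl(diphenyl)silyl]oxy}methyl)‑2,4‑dimethyl‑N‑[(1S)‑1‑phenylethyl]cyclohexan‑1‑imine 14 (not isolated), via tert‑butyl 3‑[(1S,2R,3S)‑2‑({[tert‑butyl(diphenyl)silyl]oxy}methyl)‑1,3‑dimethyl‑6‑{[(1S)‑1‑phenylethyl]imino}cyclohexyl]propanoate 15 (not isolated)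
Conditions: 11, TsOH (cat.), toluene, reflux (Dean–Stark); 12, 60 °C; then 20 % aq AcOH, THF, rt
Reagents that add atoms: tert‑butyl prop‑2‑enoate, C=CC(=O)OC(C)(C)C; water, O
Why: d'Angelo Michael reaction of the more substituted secondary enamine tautomer, in which the acrylate should add to the methyl‑bearing carbon anti to the vicinal CH2OSi group, a preference the (S)‑auxiliary is expected to reinforce by analogy with 2‑methylcyclohexanone, so that the chain ends up trans and the methyl cis to CH2OSi.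

Step 6
Reactants: 16 tert‑butyl 3‑[(1S,2R,3S)‑2‑({[tert‑butyl(diphenyl)silyl]oxy}methyl)‑1,3‑dimethyl‑6‑oxocyclohexyl]propanoate; 17 [hydroxy(tosyloxy)iodo]benzene
Product: 18 tert‑butyl 3‑[(1S,2R,3S,5R)‑2‑({[tert‑butyl(diphenyl)silyl]oxy}methyl)‑1,3‑dimethyl‑5‑[(4‑methylbenzenesulfonyl)oxy]‑6‑oxocyclohexyl]propanoate
Conditions: PhI(OH)OTs, MeCN, 70 °C
Reagents that add atoms: [hydroxy(tosyloxy)iodo]benzene, OI(OS(=O)(=O)c1ccc(C)cc1)c1ccccc1
Why: Koser α‑tosyloxylation through the enol can occur only at C5, and both approach anti to the axial C1 methyl group and equilibration of the epimerisable α‑centre should place the sulfonate equatorial (5R, cis to the propanoate chain).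

Step 7
Reactants: 18 tert‑butyl 3‑[(1S,2R,3S,5R)‑2‑({[tert‑butyl(diphenyl)silyl]oxy}methyl)‑1,3‑dimethyl‑5‑[(4‑methylbenzenesulfonyl)oxy]‑6‑oxocyclohexyl]propanoate
Product: 20 tert‑butyl 3‑[(1S,2R,4S,5R)‑5‑({[tert‑butyl(diphenyl)silyl]oxy}methyl)‑2‑formyl‑1,4‑dimethylcyclopentyl]propanoate, via tert‑butyl 3‑[(1S,2R,3S,5R,6R)‑2‑({[tert‑butyl(diphenyl)silyl]oxy}methyl)‑6‑hydroxy‑1,3‑dimethyl‑5‑[(4‑methylbenzenesulfonyl)oxy]cyclohexyl]propanoate (present as its aluminium alkoxide) 19 (not isolated)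
Conditions: DIBAL‑H (1.1 equiv), CH2Cl2, −78 °C; then Et3Al (3 equiv), −78 → 0 °C; aq Rochelle salt
Reagents that add atoms: none
Why: DIBAL‑H should reduce the activated α‑sulfonyloxy ketone far faster than the tert‑butyl ester and give the aluminium alkoxide of 19; Et3Al then assists ionisation of the secondary tosylate while the antiperiplanar C1–C6 bond shifts from the carbinol carbon C6 to C5 and the alkoxide oxygen turns C6 into the formyl group (semipinacol rearrangement). The closest known reactions are the reductive 1,2‑rearrangement of α‑sulfonyloxy ketones with DIBAL‑H/Et3Al and the classical contraction of 2‑halo‑ or 2‑sulfonyloxycyclohexanols to cyclopentanecarbaldehydes. The cyclopentane is closed by this suprafacial 1,2‑alkyl shift (C1–C5 bond formed as C1–C6 breaks), not by an exo or endo cyclisation. The new stereocentre (C2 of the cyclopentane, former C5) is formed with inversion at the tosylate carbon, so the equatorial 5R sulfonate, cis to the propanoate chain, gives the formyl group cis to that chain, and the migrating quaternary carbon retains its configuration. The step needs C–C migration to win over hydride shift, epoxide formation, elimination and lactonisation: in the chair locked by the equatorial CH2OSi and methyl groups only the ring C1–C6 bond is antiperiplanar to the equatorial C–OTs bond, the carbinol H and O cannot become anti to it, and the tert‑butyl ester should resist acylation of the aluminium alkoxide at low temperature.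

Step 8
Reactants: 20 tert‑butyl 3‑[(1S,2R,4S,5R)‑5‑({[tert‑butyl(diphenyl)silyl]oxy}methyl)‑2‑formyl‑1,4‑dimethylcyclopentyl]propanoate; 21 triphenyl(propan‑2‑yl)phosphonium iodide
Product: 23 tert‑butyl 3‑[(1R,2S,4S,5R)‑5‑(hydroxymethyl)‑1,4‑dimethyl‑2‑(2‑methylprop‑1‑en‑1‑yl)cyclopentyl]propanoate, via tert‑butyl 3‑[(1R,2S,4S,5R)‑5‑({[tert‑butyl(diphenyl)silyl]oxy}methyl)‑1,4‑dimethyl‑2‑(2‑methylprop‑1‑en‑1‑yl)cyclopentyl]propanoate 22 (not isolated)
Conditions: 21, n‑BuLi, THF, 0 °C; 20, −78 °C → rt; then TBAF, rt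
Reagents that add atoms: triphenyl(propan‑2‑yl)phosphonium iodide, CC(C)[P+](c1ccccc1)(c1ccccc1)c1ccccc1.[I-]
Why: Wittig olefination with the non‑stabilised isopropylidene ylide gives the trisubstituted alkene without an E/Z issue, addition at −78 °C should keep the α‑formyl centre intact, and fluoride then cleaves the silyl ether in the same flask.

Step 9
Reactants: 23 tert‑butyl 3‑[(1R,2S,4S,5R)‑5‑(hydroxymethyl)‑1,4‑dimethyl‑2‑(2‑methylprop‑1‑en‑1‑yl)cyclopentyl]propanoate; 24 7‑hydroxy‑2H‑chromen‑2‑one (umbelliferone)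
Product: 25 tert‑butyl 3‑[(1R,2S,4S,5R)‑1,4‑dimethyl‑2‑(2‑methylprop‑1‑en‑1‑yl)‑5‑{[(2‑oxo‑2H‑chromen‑7‑yl)oxy]methyl}cyclopentyl]propanoate
Conditions: PPh3, DIAD, THF, 0 → 40 °C
Reagents that add atoms: 7‑hydroxy‑2H‑chromen‑2‑one, O=c1ccc2ccc(O)cc2o1
Why: Mitsunobu etherification, in which the acidic phenol should displace the oxyphosphonium of the primary alcohol; no stereocentre is involved.

Step 10
Reactants: 25 tert‑butyl 3‑[(1R,2S,4S,5R)‑1,4‑dimethyl‑2‑(2‑methylprop‑1‑en‑1‑yl)‑5‑{[(2‑oxo‑2H‑chromen‑7‑yl)oxy]methyl}cyclopentyl]propanoate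
Product: 27 ferulsinaic acid, 3‑[(1R,2S,4S,5R)‑1,4‑dimethyl‑2‑(2‑methylprop‑1‑en‑1‑yl)‑5‑{[(2‑oxo‑2H‑chromen‑7‑yl)oxy]methyl}cyclopentyl]propanoic acid, via trimethylsilyl 3‑[(1R,2S,4S,5R)‑1,4‑dimethyl‑2‑(2‑methylprop‑1‑en‑1‑yl)‑5‑{[(2‑oxo‑2H‑chromen‑7‑yl)oxy]methyl}cyclopentyl]propanoate 26 (not isolated)
Conditions: TMSOTf, 2,6‑lutidine, CH2Cl2, 0 °C → rt; aq citric acid
Reagents that add atoms: none
Why: Silyl‑triflate‑mediated tert‑butyl ester cleavage (O‑silylation, loss of isobutene under lutidine buffering, hydrolysis of the silyl ester on work‑up) avoids protic acid, so the trisubstituted alkene and the coumarin should be untouched.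

**Compound list**
1 | propanal | CCC=O | starting material
2 | pent‑1‑en‑3‑one | C=CC(=O)CC | starting material
3 | (2S)‑2‑methyl‑5‑oxoheptanal | CCC(=O)CC[C@H](C)C=O | intermediate
4 | (4S)‑2,4‑dimethylcyclohex‑2‑en‑1‑one | CC1=C[C@@H](C)CCC1=O | intermediate
5 | (chloromethyl)dimethyl(propan‑2‑yloxy)silane | CC(C)O[Si](C)(C)CCl | starting material
6 | hydrogen peroxide | OO | starting material
7 | (2S,3R,4S)‑3‑{[dimethyl(propan‑2‑yloxy)silyl]methyl}‑2,4‑dimethylcyclohexan‑1‑one | C[C@@H]1C(=O)CC[C@H](C)[C@H]1C[Si](C)(C)OC(C)C | intermediate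
8 | (2S,3R,4S)‑3‑(hydroxymethyl)‑2,4‑dimethylcyclohexan‑1‑one | C[C@@H]1C(=O)CC[C@H](C)[C@H]1CO | intermediate
9 | tert‑butyl(chloro)diphenylsilane | CC(C)(C)[Si](Cl)(c1ccccc1)c1ccccc1 | starting material
10 | (2S,3R,4S)‑3‑({[tert‑butyl(diphenyl)silyl]oxy}methyl)‑2,4‑dimethylcyclohexan‑1‑one | C[C@@H]1C(=O)CC[C@H](C)[C@H]1CO[Si](c2ccccc2)(c2ccccc2)C(C)(C)C | intermediate
11 | (S)‑1‑phenylethan‑1‑amine | C[C@H](N)c1ccccc1 | starting material
12 | tert‑butyl prop‑2‑enoate | C=CC(=O)OC(C)(C)C | starting material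
13 | water | O | starting material
14 | (3R,4S)‑3‑({[tert‑butyl(diphenyl)silyl]oxy}methyl)‑2,4‑dimethyl‑N‑[(1S)‑1‑phenylethyl]cyclohexan‑1‑imine | C[C@H](N=C1CC[C@H](C)[C@@H](CO[Si](c2ccccc2)(c2ccccc2)C(C)(C)C)C1C)c1ccccc1 | intermediate
15 | tert‑butyl 3‑[(1S,2R,3S)‑2‑({[tert‑butyl(diphenyl)silyl]oxy}methyl)‑1,3‑dimethyl‑6‑{[(1S)‑1‑phenylethyl]imino}cyclohexyl]propanoate | C[C@H](N=C1CC[C@H](C)[C@@H](CO[Si](c2ccccc2)(c2ccccc2)C(C)(C)C)[C@]1(C)CCC(=O)OC(C)(C)C)c1ccccc1 | intermediate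
16 | tert‑butyl 3‑[(1S,2R,3S)‑2‑({[tert‑butyl(diphenyl)silyl]oxy}methyl)‑1,3‑dimethyl‑6‑oxocyclohexyl]propanoate | O=C1CC[C@H](C)[C@@H](CO[Si](c2ccccc2)(c2ccccc2)C(C)(C)C)[C@]1(C)CCC(=O)OC(C)(C)C | intermediate
17 | [hydroxy(tosyloxy)iodo]benzene | OI(OS(=O)(=O)c1ccc(C)cc1)c1ccccc1 | starting material
18 | tert‑butyl 3‑[(1S,2R,3S,5R)‑2‑({[tert‑butyl(diphenyl)silyl]oxy}methyl)‑1,3‑dimethyl‑5‑[(4‑methylbenzenesulfonyl)oxy]‑6‑oxocyclohexyl]propanoate | O=C1[C@H](OS(=O)(=O)c2ccc(C)cc2)C[C@H](C)[C@@H](CO[Si](c2ccccc2)(c2ccccc2)C(C)(C)C)[C@]1(C)CCC(=O)OC(C)(C)C | intermediate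
19 | tert‑butyl 3‑[(1S,2R,3S,5R,6R)‑2‑({[tert‑butyl(diphenyl)silyl]oxy}methyl)‑6‑hydroxy‑1,3‑dimethyl‑5‑[(4‑methylbenzenesulfonyl)oxy]cyclohexyl]propanoate | O[C@H]1[C@H](OS(=O)(=O)c2ccc(C)cc2)C[C@H](C)[C@@H](CO[Si](c2ccccc2)(c2ccccc2)C(C)(C)C)[C@]1(C)CCC(=O)OC(C)(C)C | intermediate
20 | tert‑butyl 3‑[(1S,2R,4S,5R)‑5‑({[tert‑butyl(diphenyl)silyl]oxy}methyl)‑2‑formyl‑1,4‑dimethylcyclopentyl]propanoate | O=C[C@@H]1C[C@H](C)[C@@H](CO[Si](c2ccccc2)(c2ccccc2)C(C)(C)C)[C@]1(C)CCC(=O)OC(C)(C)C | intermediate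
21 | triphenyl(propan‑2‑yl)phosphonium iodide | CC(C)[P+](c1ccccc1)(c1ccccc1)c1ccccc1.[I-] | starting material
22 | tert‑butyl 3‑[(1R,2S,4S,5R)‑5‑({[tert‑butyl(diphenyl)silyl]oxy}methyl)‑1,4‑dimethyl‑2‑(2‑methylprop‑1‑en‑1‑yl)cyclopentyl]propanoate | CC(C)=C[C@@H]1C[C@H](C)[C@@H](CO[Si](c2ccccc2)(c2ccccc2)C(C)(C)C)[C@]1(C)CCC(=O)OC(C)(C)C | intermediate
23 | tert‑butyl 3‑[(1R,2S,4S,5R)‑5‑(hydroxymethyl)‑1,4‑dimethyl‑2‑(2‑methylprop‑1‑en‑1‑yl)cyclopentyl]propanoate | CC(C)=C[C@@H]1C[C@H](C)[C@@H](CO)[C@]1(C)CCC(=O)OC(C)(C)C | intermediate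
24 | 7‑hydroxy‑2H‑chromen‑2‑one (umbelliferone) | O=c1ccc2ccc(O)cc2o1 | starting material
25 | tert‑butyl 3‑[(1R,2S,4S,5R)‑1,4‑dimethyl‑2‑(2‑methylprop‑1‑en‑1‑yl)‑5‑{[(2‑oxo‑2H‑chromen‑7‑yl)oxy]methyl}cyclopentyl]propanoate | CC(C)=C[C@@H]1C[C@H](C)[C@@H](COc2ccc3ccc(=O)oc3c2)[C@]1(C)CCC(=O)OC(C)(C)C | intermediate
26 | trimethylsilyl 3‑[(1R,2S,4S,5R)‑1,4‑dimethyl‑2‑(2‑methylprop‑1‑en‑1‑yl)‑5‑{[(2‑oxo‑2H‑chromen‑7‑yl)oxy]methyl}cyclopentyl]propanoate | CC(C)=C[C@@H]1C[C@H](C)[C@@H](COc2ccc3ccc(=O)oc3c2)[C@]1(C)CCC(=O)O[Si](C)(C)C | intermediate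
27 | ferulsinaic acid, 3‑[(1R,2S,4S,5R)‑1,4‑dimethyl‑2‑(2‑methylprop‑1‑en‑1‑yl)‑5‑{[(2‑oxo‑2H‑chromen‑7‑yl)oxy]methyl}cyclopentyl]propanoic acid | CC(C)=C[C@@H]1C[C@H](C)[C@@H](COc2ccc3ccc(=O)oc3c2)[C@]1(C)CCC(=O)O | target

**Total step count:** 10. **Longest linear sequence:** 10 steps (1 → 27).

**Steps most likely to fail**

Step 7. Ionisation of the secondary sulfonate may lag behind other reactions of the aluminium alkoxide, so that elimination, ethyl transfer to the newly formed formyl group or epimerisation next to it erode the outcome. The fallback sets out from 18 and returns at 20. Treatment of 18 with NaOMe in MeOH at 0 °C should add methoxide to the ketone and let the same antiperiplanar ring bond migrate with inversion (quasi‑Favorskii, semibenzilic contraction), giving methyl (1R,2S,3R,4S)‑2‑(3‑tert‑butoxy‑3‑oxopropyl)‑3‑({[tert‑butyl(diphenyl)silyl]oxy}methyl)‑2,4‑dimethylcyclopentane‑1‑carboxylate F1. LiBH4 (THF, 0 °C → rt) should reduce the methyl ester in preference to the tert‑butyl ester to tert‑butyl 3‑[(1R,2R,4S,5R)‑5‑({[tert‑butyl(diphenyl)silyl]oxy}methyl)‑2‑(hydroxymethyl)‑1,4‑dimethylcyclopentyl]propanoate F2, and Dess–Martin oxidation of F2 gives 20.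

Step 5. The secondary enamine may react too slowly at the carbon flanked by the CH2OSi‑bearing centre, or react through its less substituted tautomer at the other α‑carbon, so that the quaternary centre forms with poor conversion or regioselectivity. The fallback sets out from 10 and returns at 16. Thermodynamic silylation (TMSCl, NaI, Et3N, MeCN) should give the tetrasubstituted enol ether {[(3R,4S)‑3‑({[tert‑butyl(diphenyl)silyl]oxy}methyl)‑2,4‑dimethylcyclohex‑1‑en‑1‑yl]oxy}trimethylsilane F3. A Mukaiyama–Michael addition of F3 to tert‑butyl acrylate (Tf2NH cat., CH2Cl2, −78 °C), again anti to the CH2OSi group, passes through the silyl ketene acetal tert‑butyl trimethylsilyl acetal of the adduct F4, which aqueous work‑up hydrolyses to 16.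

Step 9. Displacement of the oxyphosphonium at a CH2 group flanked by a quaternary and a tertiary carbon may be slow, so that the betaine is consumed by side alkylation before the ether forms. The fallback sets out from 23 and returns at 25. Palladium‑catalysed C–O coupling of 23 with 7‑bromo‑2H‑chromen‑2‑one (RockPhos Pd G3, Cs2CO3, toluene, 90 °C) makes the alkoxide the nucleophile at the aryl carbon, so no substitution at the hindered carbon is needed; it gives 25 directly and makes no new compound (F0).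

**Further compounds**
F1 | step 7 | methyl (1R,2S,3R,4S)‑2‑(3‑tert‑butoxy‑3‑oxopropyl)‑3‑({[tert‑butyl(diphenyl)silyl]oxy}methyl)‑2,4‑dimethylcyclopentane‑1‑carboxylate | COC(=O)[C@@H]1C[C@H](C)[C@@H](CO[Si](c2ccccc2)(c2ccccc2)C(C)(C)C)[C@]1(C)CCC(=O)OC(C)(C)C
F2 | step 7 | tert‑butyl 3‑[(1R,2R,4S,5R)‑5‑({[tert‑butyl(diphenyl)silyl]oxy}methyl)‑2‑(hydroxymethyl)‑1,4‑dimethylcyclopentyl]propanoate | OC[C@@H]1C[C@H](C)[C@@H](CO[Si](c2ccccc2)(c2ccccc2)C(C)(C)C)[C@]1(C)CCC(=O)OC(C)(C)C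
F3 | step 5 | {[(3R,4S)‑3‑({[tert‑butyl(diphenyl)silyl]oxy}methyl)‑2,4‑dimethylcyclohex‑1‑en‑1‑yl]oxy}trimethylsilane | CC1=C(O[Si](C)(C)C)CC[C@H](C)[C@H]1CO[Si](c2ccccc2)(c2ccccc2)C(C)(C)C
F4 | step 5 | (1S,2R,3S)‑2‑({[tert‑butyl(diphenyl)silyl]oxy}methyl)‑1,3‑dimethyl‑6‑oxocyclohexyl‑substituted tert‑butyl trimethylsilyl ketene acetal (silyl ketene acetal of 16) | O=C1CC[C@H](C)[C@@H](CO[Si](c2ccccc2)(c2ccccc2)C(C)(C)C)[C@]1(C)CC=C(O[Si](C)(C)C)OC(C)(C)C
F0 | step 9 | none | none
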